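The data were computed with constants of no real substance.

I began with amounts: what each earlier run held of its charge, and what a flask charged at 0.20 M could hold of target.

| flask | substrate | remark | time |
|---|---|---|---|
| Friday's | 0.10 M | run made earlier |  |
| Thursday's | 0.40 M | run made earlier |  |
| flask | 0.20 M |  | 4.0 h |

| run | time / h | target / % | substrate / % |
|---|---|---|---|
| Friday's | 0.100 | 14.1 | 69.3 |
| Friday's | 0.200 | 18.3 | 44.4 |
| Friday's | 0.500 | 23.3 | 11.5 |
| Friday's | 1.00 | 20.6 | 0.6 |
| Friday's | 2.50 | 12.9 | 0 |
| Thursday's | 0.100 | 6.8 | 64.8 |
| Thursday's | 0.200 | 7.5 | 37.8 |
| Thursday's | 0.500 | 7.2 | 7.6 |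
| Thursday's | 1.00 | 6.4 | 1.4 |
| Thursday's | 2.50 | 4.4 | 0 |

(standard deviation of a reading: 0.5 percentage points)

- the earlier runs were read with a standard deviation of 0.5 percentage points
- a reading or a percentage of target counts all its forms, free or not

- the best time, 4.0 h at the latest, for target
- the amount of target, in percent of the substrate charged, at that time

1. I opened a ledger on Thursday's run at 0.200 h: 37.8% of the charge stood as substrate, 7.5% as target, and 54.7% went unread.
2. Between the first two readings of that run, substrate fell from 64.8% to 37.8%, but target rose only from 6.8% to 7.5%. So I took target's making and its loss to be nearly balanced while substrate lasted, a quasi-steady level.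
3. Thursday's highest reading, taken as a molar amount, gave 0.0300 M. I called this the ceiling, the [target] at which I took making and loss to balance.
4. Friday's highest reading came to 0.0233 M, below the ceiling.
5. For the new flask, I entered the ceiling as 15.0% of the charge. That put the other 85.0% under substrate and unread products, and the books closed.
6. I expected the best time between the 0.200 h of Thursday's highest reading and the 0.500 h of Friday's.
7. The forecast said 13.5% at 0.33 h, noting that “the target nearly plateaus near 0.03 M”. Its amount stood below my ceiling.

The flask gave 13.5% at 0.400 h.

    substrate → target (k = 6.10 × 10⁻⁴ s⁻¹)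
    substrate → side product A (k = 2.60 × 10⁻⁴ s⁻¹)
    target → over-reaction product (k = 7.50 × 10⁻⁵ s⁻¹)
    crystals ⇌ target, rate k4*(cs4 - [target]) while solid is left; crystals form when [target] > cs4 (solubility = 40.0 mM, k = 0.0360 s⁻¹)
    substrate + target → side product B (k = 0.0200 M⁻¹ s⁻¹)

That best was 0.0270 M, under the ceiling. The largest single effect on the highest amount of target in the flask came from the reaction of substrate with target to side product B: the run without that step reached 62.2% against 13.5%. The [target] at which that step's loss equals the making of target from substrate is 30.5 mM. For the neighbour flask charged with 0.80 M, the ceiling gave 3.75%, and that flask's best was 3.77%.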